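**Strategy.** The target is cut at the two bonds that the indoline carbons C2 and C7 (its C3 position) make to C16 and C6. This returns an aromatic N-methoxycarbonyl indole-3-carboxylate whose C2=C7 bond is a push-pull Michael acceptor. The key step is an anionic dearomatizing Michael/alkylation cascade: a side-chain ester enolate (C16) adds to C2 and closes the cyclohexane, and the C7 enolate so created displaces chloride from an N-CH2CH2Cl arm (C6), closing the azocine. Both spiro centres, the vicinal quaternary pair C2/C7 and the bicyclo[4.2.2] core arise at once. The precursor is a 2,2-disubstituted 3-silyloxypyrrolidine made from trans-3-hydroxy-L-proline, carrying the indole on one arm.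

Key step: step 12

Remark: biogenetic labels are used throughout (indoline N1, C2, C7; azocine C6, C5, N4; pyrrolidine C3, C14, C15, C20; cyclohexane C16, C17, C20, C19, C18, C2), and compounds 1, 3, 5 and 10 are assumed to be commercial.

Step 1
Reactants: 1 trans-3-hydroxy-L-proline
Product: 2 methyl (2S,3S)-3-hydroxypyrrolidine-2-carboxylate hydrochloride
Conditions: SOCl2, MeOH, 0 °C to reflux
Reagents that add atoms: methanol, CO; thionyl chloride, O=S(Cl)Cl
Why: Acid-mediated esterification with HCl made in the flask from thionyl chloride and methanol; the same HCl supplies the chloride of the ammonium salt, and neither stereocenter is touched.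

Step 2
Reactants: 2 methyl (2S,3S)-3-hydroxypyrrolidine-2-carboxylate hydrochloride; 3 2-(benzyloxy)acetaldehyde
Product: 4 methyl (2S,3S)-1-[2-(benzyloxy)ethyl]-3-hydroxypyrrolidine-2-carboxylate
Conditions: Et3N, NaBH(OAc)3, ClCH2CH2Cl, 25 °C
Reagents that add atoms: none
Why: Reductive amination through the iminium ion should alkylate the secondary amine without touching ester or alcohol; the arm is the future C5-C6 unit, and a tertiary N4 can no longer lactamize onto the later C16 ester.

Step 3
Reactants: 4 methyl (2S,3S)-1-[2-(benzyloxy)ethyl]-3-hydroxypyrrolidine-2-carboxylate; 5 tert-butyl acrylate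
Product: 7 methyl (2R,3S)-1-[2-(benzyloxy)ethyl]-2-(3-tert-butoxy-3-oxopropyl)-3-hydroxypyrrolidine-2-carboxylate, via dilithium alkoxide enolate 6 (not isolated)
Conditions: LiN(iPr)2 (2.2 equiv), THF, −78 °C; then 5, −78 °C; aq. NH4Cl
Reagents that add atoms: none
Why: Fráter–Seebach dianion formation and Michael addition: the chelated alkoxide enolate should be attacked anti to the C15 oxygen, which sets the quaternary C20 with the new propanoate arm (C17, C16) trans and the ester carbon (future C19) cis to the hydroxyl.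

Step 4
Reactants: 7 methyl (2R,3S)-1-[2-(benzyloxy)ethyl]-2-(3-tert-butoxy-3-oxopropyl)-3-hydroxypyrrolidine-2-carboxylate
Product: 8 methyl (2R,3S)-1-[2-(benzyloxy)ethyl]-2-(3-tert-butoxy-3-oxopropyl)-3-[(tert-butyldimethylsilyl)oxy]pyrrolidine-2-carboxylate
Conditions: TBSOTf, 2,6-lutidine, CH2Cl2, 0 °C
Reagents that add atoms: tert-butyldimethylsilyl trifluoromethanesulfonate, CC(C)(C)[Si](C)(C)OS(=O)(=O)C(F)(F)F
Why: Silyl triflate with a hindered pyridine base is the standard silylation of a hindered secondary alcohol next to a quaternary carbon; the bulky silyl ether later also steers the N-arm in step 12.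

Step 5
Reactants: 8 methyl (2R,3S)-1-[2-(benzyloxy)ethyl]-2-(3-tert-butoxy-3-oxopropyl)-3-[(tert-butyldimethylsilyl)oxy]pyrrolidine-2-carboxylate
Product: 9 tert-butyl 3-[(2R,3S)-1-[2-(benzyloxy)ethyl]-3-[(tert-butyldimethylsilyl)oxy]-2-formylpyrrolidin-2-yl]propanoate
Conditions: iBu2AlH (1.2 equiv), toluene, −78 °C; aq. potassium sodium tartrate
Reagents that add atoms: none
Why: Partial ester reduction: the tetrahedral aluminium hemiacetal, chelated by the alpha-amino group, should survive at −78 °C and release the aldehyde on work-up, the tert-butyl ester being inert and the alpha-quaternary aldehyde unable to epimerize.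

Step 6
Reactants: 10 methyl 2-methyl-1H-indole-3-carboxylate
Product: 11 dimethyl 2-methyl-1H-indole-1,3-dicarboxylate
Conditions: NaH, THF, 0 °C; then ClCO2Me, 0 to 25 °C
Reagents that add atoms: methyl chloroformate, COC(=O)Cl
Why: N-Acylation of the indolyl sodium salt installs the carbamate that the target carries and that makes C2=C7 a Michael acceptor.

Step 7
Reactants: 11 dimethyl 2-methyl-1H-indole-1,3-dicarboxylate
Product: 12 dimethyl 2-(bromomethyl)-1H-indole-1,3-dicarboxylate
Conditions: NBS, AIBN (cat.), PhCF3, reflux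
Reagents that add atoms: N-bromosuccinimide, O=C1CCC(=O)N1Br
Why: Wohl–Ziegler radical bromination should take the only benzylic-type C-H bonds, those of the 2-methyl group, the ring being deactivated by two acyl groups.

Step 8
Reactants: 12 dimethyl 2-(bromomethyl)-1H-indole-1,3-dicarboxylate
Product: 13 {[1,3-bis(methoxycarbonyl)-1H-indol-2-yl]methyl}triphenylphosphonium bromide
Conditions: PPh3, toluene, 80 °C
Reagents that add atoms: triphenylphosphine, c1ccc(cc1)P(c1ccccc1)c1ccccc1
Why: SN2 quaternization of the phosphine by the reactive indolylmethyl bromide.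

Step 9
Reactants: 13 {[1,3-bis(methoxycarbonyl)-1H-indol-2-yl]methyl}triphenylphosphonium bromide; 9 tert-butyl 3-[(2R,3S)-1-[2-(benzyloxy)ethyl]-3-[(tert-butyldimethylsilyl)oxy]-2-formylpyrrolidin-2-yl]propanoate
Product: 15 dimethyl 2-{2-[(2S,3S)-1-[2-(benzyloxy)ethyl]-2-(3-tert-butoxy-3-oxopropyl)-3-[(tert-butyldimethylsilyl)oxy]pyrrolidin-2-yl]ethenyl}-1H-indole-1,3-dicarboxylate (E/Z mixture), via phosphorus ylide 14 (not isolated)
Conditions: NaN(SiMe3)2, THF, −78 °C; then 9, −78 to 25 °C
Reagents that add atoms: none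
Why: Wittig olefination with the semi-stabilized ylide (conjugated with the C3 ester) forms the C19=C18 bond; the alkene geometry is irrelevant because it is hydrogenated next, and the alpha-quaternary aldehyde cannot enolize.

Step 10
Reactants: 15 dimethyl 2-{2-[(2S,3S)-1-[2-(benzyloxy)ethyl]-2-(3-tert-butoxy-3-oxopropyl)-3-[(tert-butyldimethylsilyl)oxy]pyrrolidin-2-yl]ethenyl}-1H-indole-1,3-dicarboxylate
Product: 16 dimethyl 2-{2-[(2R,3S)-2-(3-tert-butoxy-3-oxopropyl)-3-[(tert-butyldimethylsilyl)oxy]-1-(2-hydroxyethyl)pyrrolidin-2-yl]ethyl}-1H-indole-1,3-dicarboxylate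
Conditions: H2 (3 atm), Pd(OH)2 on carbon, AcOH (1 equiv), EtOAc/MeOH, 25 °C
Reagents that add atoms: none
Why: Heterogeneous hydrogenation should saturate the disubstituted alkene and hydrogenolyse the benzyl ether in one flask, leaving the aromatic N-acyl indole, the silyl ether and both ester types untouched; acetic acid keeps the amine from poisoning the catalyst.

Step 11
Reactants: 16 dimethyl 2-{2-[(2R,3S)-2-(3-tert-butoxy-3-oxopropyl)-3-[(tert-butyldimethylsilyl)oxy]-1-(2-hydroxyethyl)pyrrolidin-2-yl]ethyl}-1H-indole-1,3-dicarboxylate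
Product: 19 dimethyl 2-{2-[(2R,3S)-2-(3-tert-butoxy-3-oxopropyl)-3-[(tert-butyldimethylsilyl)oxy]-1-(2-chloroethyl)pyrrolidin-2-yl]ethyl}-1H-indole-1,3-dicarboxylate, via primary mesylate 17 (not isolated), via spiro aziridinium chloride 18 (not isolated)
Conditions: MsCl, Et3N, CH2Cl2, 0 to 25 °C; used at once
Reagents that add atoms: methanesulfonyl chloride (source of the chloride), CS(=O)(=O)Cl
Why: Mesylation, neighbouring-group displacement by N4 to the symmetrical spiro-aziridinium ion and its opening by chloride (either carbon gives the same product) should convert the amino alcohol into the 2-chloroethylamine.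

Step 12
Reactants: 19 dimethyl 2-{2-[(2R,3S)-2-(3-tert-butoxy-3-oxopropyl)-3-[(tert-butyldimethylsilyl)oxy]-1-(2-chloroethyl)pyrrolidin-2-yl]ethyl}-1H-indole-1,3-dicarboxylate
Product: 22 pentacyclic cascade product: the target skeleton with (2R,7S,15S,16R,20R) configuration carrying a tert-butyl ester at C16 and a TBS ether at C15, via open-chain potassium ester enolate 20 (not isolated), via spirocyclic potassium C7 enolate 21 (not isolated)
Conditions: KN(SiMe3)2 (1.2 equiv), THF, −78 to −20 °C; then DMPU, 25 to 45 °C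
Reagents that add atoms: none
Why: Proposed new method: KN(SiMe3)2 reversibly deprotonates the tert-butyl ester (and, unproductively, the lateral C18-H), and enolate 20 adds 6-exo-trig to C2 of the N-acyl indole-3-carboxylate, whose C2=C7 bond is a vinylogous-carbamate Michael acceptor, to give the aryl-stabilized C7 enolate 21 as the sink of the anion manifold; the closest known reactions are the SmI2 ketyl dearomatizing cyclization of N-acyl indole-3-carboxylates with alkylation of the C3 enolate, and Michael-initiated ring closures. On warming, C7 of 21 should displace chloride from C6 in an 8-exo-tet transannular alkylation that bridges the 1,4-positions of the new cyclohexane and completes the azocine. C2 is set relative to C20 because the Michael addition is reversible (the C2-C16 bond is aligned with the enolate pi system) and only the epimer with C7 cis to N4 can be drained by the irreversible alkylation. C16 is set in the same equilibrium, the bulky ester taking the pseudo-equatorial position cis to C7. C7 is set by the C15 silyloxy group, which lies on the C19 face of the pyrrolidine and pushes the N-chloroethyl arm to the C17 face, so that C6 meets the enolate face that lies over C16. The step needs C7-alkylation to beat C16- or C18-alkylation, which rests on the inertness of the primary chloride at −20 °C and on open-chain carbanions being present only in traces once 21 has formed.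

Step 13
Reactants: 22 pentacyclic tert-butyl ester TBS ether
Product: 23 target CNP0144467.1
Conditions: HCl (3 M in MeOH), 50 °C; NaHCO3 work-up
Reagents that add atoms: methanol, CO
Why: Acid-catalysed cleavage of the tert-butyl ester with Fischer esterification by the solvent, together with methanolysis of the silyl ether, should give the target in one flask; the two methyl esters exchange degenerately, the carbamate is inert and no stereocenter is touched.

**Compound list**

1 | trans-3-hydroxy-L-proline, (2S,3S)-3-hydroxypyrrolidine-2-carboxylic acid | OC(=O)[C@H]1NCC[C@@H]1O | starting material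
2 | methyl (2S,3S)-3-hydroxypyrrolidine-2-carboxylate hydrochloride | Cl.COC(=O)[C@H]1NCC[C@@H]1O | intermediate
3 | 2-(benzyloxy)acetaldehyde | O=CCOCc1ccccc1 | starting material
4 | methyl (2S,3S)-1-[2-(benzyloxy)ethyl]-3-hydroxypyrrolidine-2-carboxylate | COC(=O)[C@H]1N(CCOCc2ccccc2)CC[C@@H]1O | intermediate
5 | tert-butyl acrylate | C=CC(=O)OC(C)(C)C | starting material
6 | dilithium alkoxide enolate of 4 | [Li+].[Li+].COC([O-])=C1N(CCOCc2ccccc2)CC[C@@H]1[O-] | intermediate (not isolated)
7 | methyl (2R,3S)-1-[2-(benzyloxy)ethyl]-2-(3-tert-butoxy-3-oxopropyl)-3-hydroxypyrrolidine-2-carboxylate | CC(C)(C)OC(=O)CC[C@]1(N(CCOCc2ccccc2)CC[C@@H]1O)C(=O)OC | intermediate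
8 | methyl (2R,3S)-1-[2-(benzyloxy)ethyl]-2-(3-tert-butoxy-3-oxopropyl)-3-[(tert-butyldimethylsilyl)oxy]pyrrolidine-2-carboxylate | CC(C)(C)OC(=O)CC[C@]1(N(CCOCc2ccccc2)CC[C@@H]1O[Si](C)(C)C(C)(C)C)C(=O)OC | intermediate
9 | tert-butyl 3-[(2R,3S)-1-[2-(benzyloxy)ethyl]-3-[(tert-butyldimethylsilyl)oxy]-2-formylpyrrolidin-2-yl]propanoate | CC(C)(C)OC(=O)CC[C@]1(N(CCOCc2ccccc2)CC[C@@H]1O[Si](C)(C)C(C)(C)C)C=O | intermediate
10 | methyl 2-methyl-1H-indole-3-carboxylate | COC(=O)c1c(C)[nH]c2ccccc12 | starting material
11 | dimethyl 2-methyl-1H-indole-1,3-dicarboxylate | COC(=O)c1c(C)n(C(=O)OC)c2ccccc12 | intermediate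
12 | dimethyl 2-(bromomethyl)-1H-indole-1,3-dicarboxylate | COC(=O)c1c(CBr)n(C(=O)OC)c2ccccc12 | intermediate
13 | {[1,3-bis(methoxycarbonyl)-1H-indol-2-yl]methyl}triphenylphosphonium bromide | [Br-].COC(=O)c1c(C[P+](c2ccccc2)(c2ccccc2)c2ccccc2)n(C(=O)OC)c2ccccc12 | intermediate
14 | phosphorus ylide of 13 | COC(=O)c1c(C=P(c2ccccc2)(c2ccccc2)c2ccccc2)n(C(=O)OC)c2ccccc12 | intermediate (not isolated)
15 | dimethyl 2-{2-[(2S,3S)-1-[2-(benzyloxy)ethyl]-2-(3-tert-butoxy-3-oxopropyl)-3-[(tert-butyldimethylsilyl)oxy]pyrrolidin-2-yl]ethenyl}-1H-indole-1,3-dicarboxylate (E/Z mixture) | CC(C)(C)OC(=O)CC[C@]1(N(CCOCc2ccccc2)CC[C@@H]1O[Si](C)(C)C(C)(C)C)C=Cc1c(C(=O)OC)c2ccccc2n1C(=O)OC | intermediate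
16 | dimethyl 2-{2-[(2R,3S)-2-(3-tert-butoxy-3-oxopropyl)-3-[(tert-butyldimethylsilyl)oxy]-1-(2-hydroxyethyl)pyrrolidin-2-yl]ethyl}-1H-indole-1,3-dicarboxylate | CC(C)(C)OC(=O)CC[C@]1(N(CCO)CC[C@@H]1O[Si](C)(C)C(C)(C)C)CCc1c(C(=O)OC)c2ccccc2n1C(=O)OC | intermediate
17 | primary mesylate of 16 | CC(C)(C)OC(=O)CC[C@]1(N(CCOS(C)(=O)=O)CC[C@@H]1O[Si](C)(C)C(C)(C)C)CCc1c(C(=O)OC)c2ccccc2n1C(=O)OC | intermediate (not isolated)
18 | spiro aziridinium chloride (N4 in an aziridinium ring with C5 and C6) | [Cl-].CC(C)(C)OC(=O)CC[C@]1([N+]2(CC2)CC[C@@H]1O[Si](C)(C)C(C)(C)C)CCc1c(C(=O)OC)c2ccccc2n1C(=O)OC | intermediate (not isolated)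
19 | dimethyl 2-{2-[(2R,3S)-2-(3-tert-butoxy-3-oxopropyl)-3-[(tert-butyldimethylsilyl)oxy]-1-(2-chloroethyl)pyrrolidin-2-yl]ethyl}-1H-indole-1,3-dicarboxylate | CC(C)(C)OC(=O)CC[C@]1(N(CCCl)CC[C@@H]1O[Si](C)(C)C(C)(C)C)CCc1c(C(=O)OC)c2ccccc2n1C(=O)OC | intermediate
20 | open-chain potassium tert-butyl ester enolate of 19 (carbanion at C16) | [K+].CC(C)(C)OC([O-])=CC[C@]1(N(CCCl)CC[C@@H]1O[Si](C)(C)C(C)(C)C)CCc1c(C(=O)OC)c2ccccc2n1C(=O)OC | intermediate (not isolated)
21 | spirocyclic potassium C7 enolate (cyclohexane closed, indoline C2 spiro, N-chloroethyl arm still open) | [K+].CC(C)(C)OC(=O)[C@@H]1C[C@@]2(CC[C@@]13N(C(=O)OC)c1ccccc1C3=C([O-])OC)N(CCCl)CC[C@@H]2O[Si](C)(C)C(C)(C)C | intermediate (not isolated)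
22 | pentacyclic cascade product, (2R,7S,15S,16R,20R), tert-butyl ester at C16, methyl ester at C7, N1-methoxycarbonyl, TBS ether at C15 | CC(C)(C)OC(=O)[C@@H]1C[C@@]23CC[C@@]14N(C(=O)OC)c1ccccc1[C@@]4(C(=O)OC)CCN2CC[C@@H]3O[Si](C)(C)C(C)(C)C | intermediate
23 | CNP0144467.1, (2R,7S,15S,16R,20R), methyl esters at C16 and C7, N1-methoxycarbonyl, free 15-hydroxyl | COC(=O)[C@@H]1C[C@@]23CC[C@@]14N(C(=O)OC)c1ccccc1[C@@]4(C(=O)OC)CCN2CC[C@@H]3O | target

**Step count.** Total: 13 steps. Longest linear sequence: 10 steps (steps 1 to 5 and 9 to 13).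

**Steps most likely to fail**

Step 12. Several processes may divert the cascade. Retro-Michael leakage would let the open-chain ester enolate or the lateral C18 anion capture C6 in a six-ring alkylation. N4 may close onto C6 to the aziridinium ion, which C7 cannot open for geometric reasons. C6 may attack the enolate face over C18, or the adduct may be epimeric at C16. The Michael equilibrium may not favour the dearomatized enolate at all. The fallback uses known reactions only, sets out from 9 and returns at 22, and forms C7-C6 before C2-C16. Wittig olefination of 9 with methyl 3-oxo-4-(triphenylphosphoranylidene)butanoate should give the enone keto ester F1. Hydrogenation (H2, Pd(OH)2 on carbon) saturates the alkene and frees the primary alcohol, giving keto ester alcohol F2, and MsCl/Et3N converts it into the chloride F3. Intramolecular C-alkylation of the beta-keto ester (K2CO3, NaI, MeCN, high dilution) closes the eight-membered ring to the bicyclic keto ester F4. Condensation with phenylhydrazine gives the hydrazone F5, and Fischer indolization of this alpha-branched ketone (AcOH, heat) gives the 3H-indole F6 with the quaternary C7; the C7 diastereomers are separated. LiN(SiMe3)2 then forms the tert-butyl ester enolate, which should add across the ring to C2=N1 anti to the C7 ester, and ClCO2Me traps the anilide in the same flask to give 22.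

Step 3. The acrylate may oligomerize anionically through the adduct enolate, and attack syn to the alkoxide would erode the configuration at C20. The fallback sets out from 4 and returns at 7. The same dianion is added to tert-butyl propiolate, which cannot polymerize in this way, to give the enoate F7; homogeneous hydrogenation (H2, RhCl(PPh3)3), which spares the benzyl ether, then gives 7.

Step 9. Addition of the bulky semi-stabilized ylide to the neopentyl-type aldehyde may be slow, with attack of the ylide on the indole N-carbamate competing. The fallback sets out from 9 and returns at 15, and moves the bond formation away from the hindered carbon. Methylenation of 9 with Ph3P=CH2 gives the vinyl pyrrolidine F8. Methyl 1H-indole-3-carboxylate is N-methoxycarbonylated (NaH, ClCO2Me) to dimethyl 1H-indole-1,3-dicarboxylate F9 and brominated at C2 (LiN(iPr)2, then BrCCl2CCl2Br) to the 2-bromoindole F10. A Heck reaction of F8 with F10 (Pd(OAc)2, P(o-tol)3, K2CO3, DMF, 100 °C) forms the C18-C2 bond and should give 15 as the E isomer.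

Further compounds

F1 | step 12 | tert-butyl 3-[(2S,3S)-1-[2-(benzyloxy)ethyl]-3-[(tert-butyldimethylsilyl)oxy]-2-[(1E)-5-methoxy-3,5-dioxopent-1-en-1-yl]pyrrolidin-2-yl]propanoate | CC(C)(C)OC(=O)CC[C@]1(N(CCOCc2ccccc2)CC[C@@H]1O[Si](C)(C)C(C)(C)C)/C=C/C(=O)CC(=O)OC
F2 | step 12 | tert-butyl 3-[(2R,3S)-3-[(tert-butyldimethylsilyl)oxy]-1-(2-hydroxyethyl)-2-(5-methoxy-3,5-dioxopentyl)pyrrolidin-2-yl]propanoate | CC(C)(C)OC(=O)CC[C@]1(N(CCO)CC[C@@H]1O[Si](C)(C)C(C)(C)C)CCC(=O)CC(=O)OC
F3 | step 12 | tert-butyl 3-[(2R,3S)-3-[(tert-butyldimethylsilyl)oxy]-1-(2-chloroethyl)-2-(5-methoxy-3,5-dioxopentyl)pyrrolidin-2-yl]propanoate | CC(C)(C)OC(=O)CC[C@]1(N(CCCl)CC[C@@H]1O[Si](C)(C)C(C)(C)C)CCC(=O)CC(=O)OC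
F4 | step 12 | bicyclic beta-keto ester (pyrrolidine fused at N4-C20 to an eight-membered ring, C7-C6 bond closed, ketone at C2, C7 epimers) | CC(C)(C)OC(=O)CC[C@@]12CCC(=O)C(C(=O)OC)CCN1CC[C@@H]2O[Si](C)(C)C(C)(C)C
F5 | step 12 | phenylhydrazone of F4 | CC(C)(C)OC(=O)CC[C@@]12CCC(=NNc3ccccc3)C(C(=O)OC)CCN1CC[C@@H]2O[Si](C)(C)C(C)(C)C
F6 | step 12 | 3H-indole with quaternary C7 (methyl ester and C6), C2=N1 imine, azocine closed, propanoate arm open | CC(C)(C)OC(=O)CC[C@@]12CCC3=Nc4ccccc4[C@@]3(C(=O)OC)CCN1CC[C@@H]2O[Si](C)(C)C(C)(C)C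
F7 | step 3 | methyl (2R,3S)-1-[2-(benzyloxy)ethyl]-2-(3-tert-butoxy-3-oxoprop-1-en-1-yl)-3-hydroxypyrrolidine-2-carboxylate (E/Z mixture) | CC(C)(C)OC(=O)C=C[C@]1(N(CCOCc2ccccc2)CC[C@@H]1O)C(=O)OC
F8 | step 9 | tert-butyl 3-[(2S,3S)-1-[2-(benzyloxy)ethyl]-3-[(tert-butyldimethylsilyl)oxy]-2-ethenylpyrrolidin-2-yl]propanoate | CC(C)(C)OC(=O)CC[C@]1(N(CCOCc2ccccc2)CC[C@@H]1O[Si](C)(C)C(C)(C)C)C=C
F9 | step 9 | dimethyl 1H-indole-1,3-dicarboxylate | COC(=O)c1cn(C(=O)OC)c2ccccc12
F10 | step 9 | dimethyl 2-bromo-1H-indole-1,3-dicarboxylate | COC(=O)c1c(Br)n(C(=O)OC)c2ccccc12
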